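**Retrosynthetic overview**
1. Target 5 is the free-acid form of the bis(triethylammonium) salt 4; the last disconnection is a simple cation exchange.
2. Both aryl O–S bonds of 4 disconnect to diosmetin 1 (commercial 5,7,3'-trihydroxy-4'-methoxyflavone) and the SO3–triethylamine adduct 2.
3. No ring is formed: ring A, ring C (the chromone) and ring B are bought intact in 1.
4. The only selectivity issue is 7-OH and 3'-OH over the 5-OH, which is hydrogen-bonded to the C4 carbonyl and does not react.

Assumption: the target has no stereocentre (it is achiral), so no stereocontrol is needed; it is delivered as the free bis(hydrogen sulfate) exactly as drawn, and diosmetin is taken as a commercial starting material.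

**Route**

Step 1
Reactants: 1 diosmetin (5,7,3'-trihydroxy-4'-methoxyflavone); 2 sulfur trioxide–triethylamine complex
Product: 4 bis(triethylammonium) diosmetin 7,3'-disulfate, via triethylammonium diosmetin 7-sulfate 3 (not isolated)
Conditions: 2 (5 equiv), N,N-dimethylacetamide, 65 °C, 16 h; precipitate with Et2O; reversed-phase C18 chromatography (H2O/MeOH)
Reagents that add atoms: sulfur trioxide–triethylamine complex, CC[N+](CC)(CC)S(=O)(=O)[O-]
Why: Phenol O-sulfation (sulfuryl transfer from the SO3–amine adduct) takes the acidic 7-OH first and then the 3'-OH, while the 5-OH is held in a strong intramolecular hydrogen bond to the C4 carbonyl and stays free; no stereocentre is involved.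

Step 2
Reactants: 4 bis(triethylammonium) diosmetin 7,3'-disulfate
Product: 5 luteolin 4'-methyl ether 7,3'-disulfate (diosmetin 7,3'-bis(hydrogen sulfate))
Conditions: sulfonic acid cation-exchange resin (H+ form), H2O, 0–5 °C, short contact; freeze-dry at once
Reagents that add atoms: none
Why: Cation exchange (proton transfer) lets the resin take up Et3NH+ and release H+, giving the neutral bis(hydrogen sulfate) while the cold, brief, purely aqueous handling keeps the acid-labile aryl O–S bonds intact; no stereocentre is involved.

**Compound list**
1 | diosmetin (5,7,3'-trihydroxy-4'-methoxyflavone) | COc1ccc(-c2cc(=O)c3c(O)cc(O)cc3o2)cc1O | starting material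
2 | sulfur trioxide–triethylamine complex | CC[N+](CC)(CC)S(=O)(=O)[O-] | starting material
3 | triethylammonium diosmetin 7-sulfate (main mono-sulfate formed on the way) | COc1ccc(-c2cc(=O)c3c(O)cc(OS(=O)(=O)[O-])cc3o2)cc1O.CC[NH+](CC)CC | intermediate
4 | bis(triethylammonium) diosmetin 7,3'-disulfate | COc1ccc(-c2cc(=O)c3c(O)cc(OS(=O)(=O)[O-])cc3o2)cc1OS(=O)(=O)[O-].CC[NH+](CC)CC.CC[NH+](CC)CC | intermediate
5 | luteolin 4'-methyl ether 7,3'-disulfate (5-hydroxy-4'-methoxyflavone 7,3'-bis(hydrogen sulfate)) | COc1ccc(-c2cc(=O)c3c(O)cc(OS(=O)(=O)O)cc3o2)cc1OS(=O)(=O)O | target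

**Totals**
Total step count: 2. Longest linear sequence: 2 steps (1 → 4 → 5).

**Steps most likely to fail** (the route has only two steps, so both are ranked and there is no third)

Most likely to fail, step 2: the free aryl hydrogen sulfate is a strong acid that can catalyse its own desulfation during resin contact or concentration, and exchange may be incomplete. The fallback liberates the acid by stoichiometric precipitation instead of ion exchange. It sets out from 4, which is treated with Ba(OH)2 (1.0 equiv) in water and freed of triethylamine by evaporation to give the barium salt C16H10BaO12S2, barium diosmetin 7,3'-disulfate F3. Cold dilute H2SO4 (exactly 1.00 equiv) is then added so that BaSO4 precipitates. After filtration and immediate freeze-drying of the filtrate, the fallback comes back to the route at 5.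

Second, step 1: sulfation may stop at mono-sulfates, give traces of 5-O-sulfate, or give polar salts that cannot be separated cleanly. The fallback uses a masked sulfate diester that can be purified on silica. It sets out from 1, which is treated with 2,2,2-trichloroethyl chlorosulfate (ClS(=O)(=O)OCC(Cl)(Cl)Cl, 2.2 equiv), Et3N and catalytic DMAP in THF at 0 °C to room temperature. This gives the neutral diosmetin 7,3'-bis(2,2,2-trichloroethyl sulfate) F1, whose regiochemistry and purity are secured by ordinary chromatography. Zn dust and HCO2NH4 in MeOH at room temperature then unmask both sulfates by reductive elimination to give bis(ammonium) diosmetin 7,3'-disulfate F2. F2 is passed over the acidic resin of step 2 in place of 4, and the fallback comes back to the route at 5.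

Further compounds
F1 | step 1 | diosmetin 7,3'-bis(2,2,2-trichloroethyl sulfate) | COc1ccc(-c2cc(=O)c3c(O)cc(OS(=O)(=O)OCC(Cl)(Cl)Cl)cc3o2)cc1OS(=O)(=O)OCC(Cl)(Cl)Cl
F2 | step 1 | bis(ammonium) diosmetin 7,3'-disulfate | COc1ccc(-c2cc(=O)c3c(O)cc(OS(=O)(=O)[O-])cc3o2)cc1OS(=O)(=O)[O-].[NH4+].[NH4+]
F3 | step 2 | barium diosmetin 7,3'-disulfate (C16H10BaO12S2) | COc1ccc(-c2cc(=O)c3c(O)cc(OS(=O)(=O)[O-])cc3o2)cc1OS(=O)(=O)[O-].[Ba+2]
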